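The earlier runs and the new flask were generated by integration on assumed constants, and the scatter is random.

Add up electrophile and target in each row of the earlier runs, elm and alder, before reckoning anything else. The flasks asked about, beta, delta and theta, differ from these runs in free base and time.

| flask | electrophile | nucleophile | free base | protic impurity | remark | time |
|---|---|---|---|---|---|---|
| elm | 1 M | 1.8 M | 0.26 M | 0.50 M | run made earlier |  |
| alder | 1 M | 1.8 M | 0.51 M | 0.50 M | run made earlier |  |
| beta | 1.0 M | 1.80 M | 0.300 M | 0.500 M |  | 80 min |
| delta | 1.0 M | 1.80 M | 0.450 M | 0.500 M |  | 80 min |
| theta | 1.0 M | 1.80 M | 0.670 M | 0.500 M |  | 80 min |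

| run | time / min | electrophile / % | target / % |
|---|---|---|---|
| elm | 6.00 | 41 | 12 |
| elm | 12.0 | 32 | 20 |
| elm | 20.0 | 24 | 25 |
| elm | 25.0 | 20 | 27 |
| elm | 30.0 | 16 | 31 |
| elm | 40.0 | 15 | 35 |
| alder | 3.00 | 48 | 7 |
| alder | 5.00 | 42 | 12 |
| alder | 8.00 | 37 | 13 |
| alder | 15.0 | 26 | 21 |
| alder | 25.0 | 21 | 29 |
| alder | 40.0 | 13 | 34 |

(scatter of a reading: 1.5 percentage points)

* part of the electrophile that has reacted at the end, beta
* part of the electrophile that has reacted at the end, delta
* part of the electrophile that has reacted at the end, theta
* what raising the concentration of free base from its lowest to its highest value here does to the part of the electrophile that has reacted (changes below 5 percentage points count as none) (no change / it falls / it rises)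

- what is said of acid set free includes crystals
- crystals is a solid; its amount is given per volume of the solution
- steps under discussion: crystals <-> acid set free; free base + target -> over-reaction product; nucleophile + acid set free <-> protonated nucleophile; electrophile + protic impurity -> quenched substrate; acid set free + free base <-> salt of the base; electrophile + nucleophile -> acid set free + target

Read down the elm table. By its first reading 47.0% of the charge is neither electrophile nor target, and by its last reading 50.0%, a growth of 3 percentage points against a scatter of 1.5 points on each reading. Alder ends at 53.0%.

Dividing one column's change by the other's removes time. Before the first elm reading, target gains 0.203 per unit of electrophile lost, but between first and last reading it gains 0.885. The early loss therefore goes elsewhere, and protic impurity is the candidate partner.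

This gives 50.0% as the quench share Q, protic impurity charged over electrophile charged. It is the part of the electrophile lost early if each impurity takes one electrophile, the impurity being the limiting reagent of that step.

Read as first order between its first and last readings, the electrophile of elm gives a decay constant k of 0.0296 min⁻¹, and alder, with twice the free base, ends 2 points lower, against a scatter of 1.5 points. Continued to 80 min, my own reckoning leaves 4.60% of the electrophile, so it puts the reacted part at 95.4% in each of beta, delta and theta.

The forecast, close to this, gives 94%, 95% and 96%, with no change as the trend, and says: “Over-reaction consumes target, not electrophile.”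

The flasks give 94.4%, 94.4% and 94.5%, so the trend is no change, with a change of 0.05 points.

    crystals ⇌ acid set free, rate k1*(cs1 - [acid set free]) while solid is left; crystals form when [acid set free] > cs1 (solubility = 0.350 M, k = 3.10 min⁻¹)
    free base + target → over-reaction product (k = 0.00470 L mol⁻¹ min⁻¹)
    nucleophile + acid set free ⇌ protonated nucleophile, settled at all times (K = 130 L mol⁻¹)
    electrophile + protic impurity → quenched substrate (k = 1.00 L mol⁻¹ min⁻¹)
    acid set free + free base ⇌ salt of the base, settled at all times (K = 7.40 L mol⁻¹)
    electrophile + nucleophile → acid set free + target (k = 0.0230 L mol⁻¹ min⁻¹)

In delta the quench ran ahead of the step with nucleophile: at 0.828 min the protic impurity had a half-life of 0.96 min by the quench, shorter than the 17 min of electrophile by the step with nucleophile, and at 80.0 min quenched substrate stands at 50.0% against Q of 50.0%, with protic impurity at 0%. Of their turnover up to 80 min, delta's step with nucleophile had half done by 14.8 min and its over-reaction by 47.0 min, and from beta to theta over-reaction product went from 3.26% to 6.93% while the reacted part of the electrophile moved by 0.05 points.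

A neighbouring flask is delta with 0.20 M of protic impurity, so there Q becomes 20.0%, leaving 80.0% of the electrophile for the nucleophile. Computed, this neighbour holds 20.0% quenched substrate and 57.9% target at 80.0 min, with 84.5% of its electrophile reacted.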